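In the dusk run, Ze falls from 14.8% at 2.50 h to 10.7% at 6.00 h, a fall in ln Ze of 0.0927 h⁻¹. The autumn run, read from 1.33 h to 6.00 h, gives 0.180 h⁻¹.

in all of them: Za 0.30 M

| run | Zb | Zc | remark | time |
|---|---|---|---|---|
| dusk | 1.3 M | 0.30 M | run made earlier |  |
| autumn | 2 M | 0.30 M | run made earlier |  |
| alpha | 0.900 M | 0.300 M |  | 8.0 h |
| delta | 0.900 M | 0.300 M |  | 12 h |
| beta | 0.900 M | 0.300 M |  | 20 h |

| run | time / h | Ze / % | Za / % |
|---|---|---|---|
| dusk | 0.500 | 12.4 | 14.0 |
| dusk | 0.833 | 13.2 | 12.1 |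
| dusk | 1.33 | 13.2 | 12.0 |
| dusk | 2.50 | 14.8 | 10.7 |
| dusk | 4.00 | 13.3 | 8.4 |
| dusk | 6.00 | 10.7 | 7.3 |
| autumn | 0.417 | 14.4 | 13.4 |
| autumn | 1.33 | 14.4 | 10.1 |
| autumn | 2.50 | 12.5 | 7.4 |
| autumn | 4.00 | 9.5 | 5.5 |
| autumn | 5.00 | 7.5 | 5.7 |
| autumn | 6.00 | 6.2 | 3.5 |

(scatter of a reading: 0.5 percentage points)



- which of the two there is more of at the end, alpha (Zh / Ze)
- which of the two there is more of at the end, delta (Zh / Ze)
- which of the two there is more of at the end, beta (Zh / Ze)
- amount of Ze at the end, in percent of the Za charged, alpha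
- amount of Ze at the end, in percent of the Za charged, delta
- amount of Ze at the end, in percent of the Za charged, beta

The zero of our scale is a loss proportional to c(Zb), order one. But from dusk to autumn c(Zb) rises by a factor of 1.54 and the read constant by 1.94, so the read order is 1.55, between one and two. For the 0.900 M of alpha this gives 0.0525 h⁻¹: the loss constant, the hourly fall of ln Ze after the peak, a pseudo-first-order constant for a given charge of Zb.

Now we bracket Ze in alpha at 8.0 h. Dusk's line, run back to zero time, starts at 18.7%, and we take that start for alpha too. From above, a flask losing nothing after the peak stays at dusk's peak reading, 14.8%. From below, alpha has less Zb than dusk, so dusk's own constant gives a floor of 8.91%. Order one tightens the floor to 11.2%, and order two lowers the ceiling to 13.1%. Our own figure, from the read order, is 12.3%.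

The forecast says 11.5%, 9.5% and 6.4%, with Zh ahead each time, and notes that “Za and Ze decline slowly together”. Its alpha figure lies inside the bracket, below ours.

Alpha gives 12.4%, delta 10.4% and beta 7.52%, while Zh stands at 33.8%, 44.8% and 58.7%.

Za + Zb → Ze (k = 2.39 × 10⁻⁴ L mol⁻¹ s⁻¹); Zc + Zb → Zf (k = 5.44 × 10⁻⁴ L mol⁻¹ s⁻¹); Za + Zc → Zg (k = 5.15 × 10⁻⁴ L mol⁻¹ s⁻¹); Za ⇌ Zd (K = 4.24, k = 0.00207 s⁻¹); Zb + Ze → Zh (k = 1.89 × 10⁻⁴ L mol⁻¹ s⁻¹) Free Zb in alpha is 43.0% of its charge at 8.00 h. Carried from alpha's end to delta's, 0.0525 h⁻¹ gives 10.0% against 10.4%. Carried on to the neighbour flask, delta read at 50 h, it gives 1.42%. That flask holds 3.08% of Ze, with free Zb down from 36.3% to 17% of its charge.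

The data were generated by integration on assumed constants; scatter was added.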